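**Retrosynthetic overview**
1. The C4–O ether is cut last (Mitsunobu): 4-hydroxy-5-methylcoumarin plus an (E)-allylic alcohol carrying the oxabicycle.
2. The allylic alcohol comes from a terminal alkyne (syn methylalumination/CH2O fixes E), the alkyne from a methyl ketone, and the ketone from a bicyclic carboxylic acid plus but-3-en-2-one (decarboxylative radical addition sets C2 exo).
3. The 7-oxabicyclo[2.2.1]heptane acid comes from quasi-Favorskii ring contraction of a 2-bromo-8-oxabicyclo[3.2.1]octan-3-one.
4. The bromoketone comes from an enantioselective (4+3) cycloaddition of 2-methylfuran with the siloxyallyl cation from 1,3-dibromo-3-methylbutan-2-one (sets both bridgeheads).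
5. Ring order: oxabicyclo[3.2.1]octene first, then contraction to the oxabicyclo[2.2.1]heptane; separately the benzene ring (acetoacetate/crotonaldehyde annulation, aromatisation) and then the pyranone ring (Dieckmann).

Assumption: 1 is purchased as such, and the squaramide enantiomer that leads to the (1R,5S) series is identified in a preliminary screen.

SQ (catalyst, step 1) = 3-{[3,5-bis(trifluoromethyl)phenyl]amino}-4-{[3,3-dimethyl-1-oxo-1-[2-(phenanthren-9-yl)pyrrolidin-1-yl]butan-2-yl]amino}cyclobut-3-ene-1,2-dione (unlike diastereomer), as the enantiomer that leads to 4.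

**Step 1**
Reactants: 1 1,3-dibromo-3-methylbutan-2-one; 2 2-methylfuran
Product: 4 (1R,2S,5S)-2-bromo-1,4,4-trimethyl-8-oxabicyclo[3.2.1]oct-6-en-3-one, via silyl enol ether 3 (not isolated)
Conditions: 1, Et3SiOTf (1.05 equiv), iPr2NEt (1.1 equiv), toluene, −20 °C, solution decanted from the ammonium triflate; then 2 (3 equiv), SQ (10 mol %), Et3SiOTf (10 mol %), toluene, −78 °C; aq. NaHCO3
Reagents that add atoms: none
Why: Proposed new method: soft enolisation gives the 2-siloxyallyl bromide 3, from which the squaramide·Et3SiOTf pair (a hydrogen-bond-donor-enhanced silyl Lewis acid) abstracts the tertiary bromide as Et3SiBr, leaving a 1-bromo-3,3-dimethyl-2-siloxyallyl cation in a contact ion pair with the squaramide-bound triflate, so 2-methylfuran adds to one face only (first bond from the unsubstituted furan C5 to the CMe2 terminus, ring closure from the methyl-bearing C2 to the CHBr terminus, compact transition state placing Br equatorial), which sets C1 (R), C5 (S) and the 1-methyl/2-bromo regiochemistry before silyl transfer back to triflate closes the cycle; the closest known reaction type is the squaramide/silyl triflate co-catalysed enantioselective (4+3) cycloaddition of furans with acetal-derived siloxyallyl cations (and the racemic (4+3) of α-halo-ketone-derived oxyallyl cations), not yet shown for a bromide-derived, bromine-bearing oxyallyl cation with a tertiary terminus.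

**Step 2**
Reactants: 4
Product: 5 (1R,2S,5S)-2-bromo-1,4,4-trimethyl-8-oxabicyclo[3.2.1]octan-3-one
Conditions: KO2CN=NCO2K (6 equiv), AcOH (12 equiv), MeOH, 0 °C to rt
Reagents that add atoms: none
Why: Diimide reduction transfers H2 to the strained bridge alkene and leaves the C–Br bond and the ketone alone (Pd/H2 would risk hydrogenolysis); saturating here avoids retro-cycloaddition of the later oxanorbornene and homoallyl radical rearrangement in step 4, and no stereocentre changes.

**Step 3**
Reactants: 5
Product: 7 (1R,2R,4S)-1,3,3-trimethyl-7-oxabicyclo[2.2.1]heptane-2-carboxylic acid, via ketone hydrate 6 (not isolated)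
Conditions: KOH (6 equiv), H2O/1,4-dioxane 1:1, 60 °C; then aq. HCl to pH 2
Reagents that add atoms: potassium hydroxide, [K+].[OH-]
Why: Quasi-Favorskii (semibenzilic) ring contraction: C4 is quaternary so no cyclopropanone can form, hydroxide adds to the ketone and the alkoxide of 6 pushes the C3–C4 bond (antiperiplanar to the equatorial C2–Br bond) onto C2 with loss of bromide, a 1,2-shift that converts the oxabicyclo[3.2.1]octane into the 7-oxabicyclo[2.2.1]heptane with C3 as the carboxyl group; an axial-bromide epimer equilibrates through the enolate, the bridgeheads are untouched, and the C2 configuration formed (inversion, endo-CO2H) does not matter because step 4 erases it.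

**Step 4**
Reactants: 7; 8 but-3-en-2-one
Product: 10 4-[(1R,2S,4S)-1,3,3-trimethyl-7-oxabicyclo[2.2.1]heptan-2-yl]butan-2-one, via secondary alkyl radical 9 (not isolated)
Conditions: 8 (2 equiv), Ir[dF(CF3)ppy]2(dtbbpy)PF6 (1 mol %), K2HPO4 (1.2 equiv), DMF, blue LEDs, rt
Reagents that add atoms: none
Why: Photoredox decarboxylative Giese addition: the excited trivalent iridium photocatalyst oxidises the carboxylate, CO2 loss gives radical 9, and the enone adds on the exo face (the oxygen-bridge side, away from the endo hydrogens of the CH2CH2 bridge), which sets C2 as S with the side chain exo before reduction and protonation of the α-keto radical.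

**Step 5**
Reactants: 10
Product: 12 (1R,2S,4S)-2-(but-3-yn-1-yl)-1,3,3-trimethyl-7-oxabicyclo[2.2.1]heptane, via enol phosphate 11 (not isolated)
Conditions: LiN(iPr)2 (1.1 equiv), THF, −78 °C; ClP(O)(OEt)2 (1.15 equiv), −78 °C to rt; then LiN(iPr)2 (2.3 equiv), −78 °C to rt; aq. NH4Cl
Reagents that add atoms: none
Why: Kinetic deprotonation of the methyl group, O-phosphorylation and base-induced elimination of diethyl phosphate (one-pot methyl ketone to terminal alkyne conversion) give the alkyne without touching the ring stereocentres.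

**Step 6**
Reactants: 12
Product: 15 (2E)-3-methyl-5-[(1R,2S,4S)-1,3,3-trimethyl-7-oxabicyclo[2.2.1]heptan-2-yl]pent-2-en-1-ol, via alkenylalane 13 (not isolated), via lithium alkenylaluminate 14 (not isolated)
Conditions: Me3Al (2.5 equiv), Cp2ZrCl2 (0.25 equiv), CH2Cl2, 0 °C to rt; evaporate; THF, n-BuLi (1.05 equiv), −78 °C; (CH2O)n (5 equiv), to rt; aq. HCl
Reagents that add atoms: trimethylaluminium, C[Al](C)C; paraformaldehyde (as formaldehyde), C=O
Why: Negishi zirconium-catalysed methylalumination adds Me and Al syn across the alkyne with Al on the terminal carbon, and the aluminate captures formaldehyde with retention, which fixes the (E)-trisubstituted alkene.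

**Step 7**
Reactants: 16 methyl acetoacetate; 17 (E)-but-2-enal
Product: 20 methyl 6-methyl-2-oxocyclohex-3-ene-1-carboxylate, via Michael adduct 18 (not isolated), via aldol 19 (not isolated)
Conditions: NaOMe (0.1 equiv), MeOH, −10 to 0 °C; then HCl gas, 0 °C to rt
Reagents that add atoms: none
Why: Base-catalysed Michael addition of the acetoacetate to the enal followed by acid-promoted intramolecular aldol condensation (Robinson-type annulation) builds the six-membered ring with the methyl next to the ester carbon; the racemic stereocentres are destroyed in step 8.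

**Step 8**
Reactants: 20
Product: 22 methyl 2-hydroxy-6-methylbenzoate, via bromo keto ester 21 (not isolated)
Conditions: Br2 (1.05 equiv), AcOH, 0 °C to rt; then 90 °C
Reagents that add atoms: none
Why: α-Bromination of the β-keto ester and thermal dehydrobromination give a cyclohexadienone that tautomerises to the phenol (oxidative aromatisation).

**Step 9**
Reactants: 22; 23 acetyl chloride
Product: 25 4-hydroxy-5-methyl-2H-chromen-2-one, via aryl acetate 24 (not isolated)
Conditions: NaH (1.05 equiv), THF, 0 °C; 23 (1.05 equiv), 0 °C to rt; then LiN(SiMe3)2 (2.3 equiv), −78 °C to rt; aq. HCl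
Reagents that add atoms: none
Why: O-Acetylation of the sodium phenoxide followed by intramolecular Claisen (Dieckmann-type) condensation of the acetate enolate onto the neighbouring methyl ester closes the 4-hydroxypyranone ring.

**Step 10**
Reactants: 15; 25
Product: 26 4-{[(2E)-3-methyl-5-[(1R,2S,4S)-1,3,3-trimethyl-7-oxabicyclo[2.2.1]heptan-2-yl]pent-2-en-1-yl]oxy}-5-methyl-2H-chromen-2-one
Conditions: PPh3 (1.3 equiv), DIAD (1.3 equiv), THF, 0 °C to rt
Reagents that add atoms: none
Why: Mitsunobu etherification: the acidic enol OH of 25 is O-alkylated by SN2 on the alkoxyphosphonium of the primary allylic alcohol, leaving the alkene geometry and the three ring stereocentres untouched.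

**Compound list**
1 | 1,3-dibromo-3-methylbutan-2-one | BrCC(=O)C(C)(C)Br | starting material
2 | 2-methylfuran | Cc1ccco1 | starting material
3 | (Z)-[(1,3-dibromo-3-methylbut-1-en-2-yl)oxy]triethylsilane | Br/C=C(\O[Si](CC)(CC)CC)C(C)(C)Br | intermediate
4 | (1R,2S,5S)-2-bromo-1,4,4-trimethyl-8-oxabicyclo[3.2.1]oct-6-en-3-one | Br[C@@H]1C(=O)C(C)(C)[C@@H]2C=C[C@@]1(C)O2 | intermediate
5 | (1R,2S,5S)-2-bromo-1,4,4-trimethyl-8-oxabicyclo[3.2.1]octan-3-one | Br[C@@H]1C(=O)C(C)(C)[C@@H]2CC[C@@]1(C)O2 | intermediate
6 | (1R,2S,5S)-2-bromo-1,4,4-trimethyl-8-oxabicyclo[3.2.1]octane-3,3-diol (present as its potassium alkoxide) | Br[C@@H]1C(O)(O)C(C)(C)[C@@H]2CC[C@@]1(C)O2 | intermediate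
7 | (1R,2R,4S)-1,3,3-trimethyl-7-oxabicyclo[2.2.1]heptane-2-carboxylic acid (2-endo) | OC(=O)[C@@H]1C(C)(C)[C@@H]2CC[C@@]1(C)O2 | intermediate
8 | but-3-en-2-one | CC(=O)C=C | starting material
9 | (1S,4S)-1,3,3-trimethyl-7-oxabicyclo[2.2.1]heptan-2-yl radical | [CH]1C(C)(C)[C@@H]2CC[C@@]1(C)O2 | intermediate
10 | 4-[(1R,2S,4S)-1,3,3-trimethyl-7-oxabicyclo[2.2.1]heptan-2-yl]butan-2-one | CC(=O)CC[C@H]1C(C)(C)[C@@H]2CC[C@@]1(C)O2 | intermediate
11 | diethyl 4-[(1R,2S,4S)-1,3,3-trimethyl-7-oxabicyclo[2.2.1]heptan-2-yl]but-1-en-2-yl phosphate | C=C(OP(=O)(OCC)OCC)CC[C@H]1C(C)(C)[C@@H]2CC[C@@]1(C)O2 | intermediate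
12 | (1R,2S,4S)-2-(but-3-yn-1-yl)-1,3,3-trimethyl-7-oxabicyclo[2.2.1]heptane | C#CCC[C@H]1C(C)(C)[C@@H]2CC[C@@]1(C)O2 | intermediate
13 | dimethyl{(1E)-2-methyl-4-[(1R,2S,4S)-1,3,3-trimethyl-7-oxabicyclo[2.2.1]heptan-2-yl]but-1-en-1-yl}alane | C[Al](C)/C=C(\C)CC[C@H]1C(C)(C)[C@@H]2CC[C@@]1(C)O2 | intermediate
14 | lithium butyl(dimethyl){(1E)-2-methyl-4-[(1R,2S,4S)-1,3,3-trimethyl-7-oxabicyclo[2.2.1]heptan-2-yl]but-1-en-1-yl}aluminate | [Li+].CCCC[Al-](C)(C)/C=C(\C)CC[C@H]1C(C)(C)[C@@H]2CC[C@@]1(C)O2 | intermediate
15 | (2E)-3-methyl-5-[(1R,2S,4S)-1,3,3-trimethyl-7-oxabicyclo[2.2.1]heptan-2-yl]pent-2-en-1-ol | OC/C=C(\C)CC[C@H]1C(C)(C)[C@@H]2CC[C@@]1(C)O2 | intermediate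
16 | methyl acetoacetate | CC(=O)CC(=O)OC | starting material
17 | (E)-but-2-enal | C/C=C/C=O | starting material
18 | methyl 2-acetyl-3-methyl-5-oxopentanoate (racemic, diastereomer mixture) | CC(=O)C(C(=O)OC)C(C)CC=O | intermediate
19 | methyl 4-hydroxy-6-methyl-2-oxocyclohexane-1-carboxylate (racemic, diastereomer mixture) | COC(=O)C1C(C)CC(O)CC1=O | intermediate
20 | methyl 6-methyl-2-oxocyclohex-3-ene-1-carboxylate (racemic) | COC(=O)C1C(C)CC=CC1=O | intermediate
21 | methyl 1-bromo-6-methyl-2-oxocyclohex-3-ene-1-carboxylate (racemic) | COC(=O)C1(Br)C(C)CC=CC1=O | intermediate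
22 | methyl 2-hydroxy-6-methylbenzoate | COC(=O)c1c(C)cccc1O | intermediate
23 | acetyl chloride | CC(=O)Cl | starting material
24 | methyl 2-acetoxy-6-methylbenzoate | COC(=O)c1c(C)cccc1OC(C)=O | intermediate
25 | 4-hydroxy-5-methyl-2H-chromen-2-one | Cc1cccc2oc(=O)cc(O)c12 | intermediate
26 | 4-{[(2E)-3-methyl-5-[(1R,2S,4S)-1,3,3-trimethyl-7-oxabicyclo[2.2.1]heptan-2-yl]pent-2-en-1-yl]oxy}-5-methyl-2H-chromen-2-one | C/C(=C\COc1cc(=O)oc2cccc(C)c12)CC[C@H]1C(C)(C)[C@@H]2CC[C@@]1(C)O2 | target

**Totals**
Total steps: 10. Longest linear sequence: 7 (steps 1 to 6, then step 10).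

**Steps most likely to fail, with fallbacks**

Step 1 (proposed new enantioselective (4+3)). Risks are low enantioselectivity, Friedel–Crafts alkylation of the furan instead of ring closure, and the wrong regioisomer. The fallback uses only known chemistry and sets out from 1 and 2. They are combined with Et3N in CF3CH2OH (0 °C to rt), the established base-mediated generation of a halogenated oxyallyl cation from an α,α'-dibromo ketone, to give racemic bromoketone F1. Diimide reduction as in step 2 gives racemic saturated bromoketone F2, and the KOH ring contraction of step 3 gives racemic acid F3. Classical resolution follows: the 1-phenylethylammonium salt F4 of the (1R,2R,4S) acid is crystallised (the amine is used in whichever antipode gives the less soluble salt with that enantiomer) and acidified. The route is rejoined at 7, at the cost of half the material.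

Step 3 (hydroxide-triggered ring contraction). Risks are enolisation of the bromoketone with β-elimination of the oxygen bridge, and slow hydroxide addition to the hindered ketone. The fallback sets out from 5 and replaces reversible hydroxide addition by irreversible hydride addition followed by a separate oxidation. LiAlH4 (THF, −78 °C to rt) gives the bromohydrin alkoxide F5, which undergoes the same 1,2-shift on warming to give aldehyde F6; this is reduced in the flask to primary alcohol F7. Oxidation (TEMPO cat., NaOCl, then NaClO2) returns to the route at 7.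

Step 10 (Mitsunobu). Risks are alkylation at the 2-oxygen (a 2-alkoxychromone) or at C3, made worse by the peri 5-methyl group. The fallback sets out from 25 and 15 and makes the C4–O bond by addition–elimination instead. Compound 25 is heated with POCl3 (100 °C) to give 4-chloro-5-methylcoumarin F8. The sodium alkoxide of 15 (NaH, THF, 0 °C) then displaces chloride at C4 and the route is rejoined at 26.

**Further compounds**
F1 | step 1 | racemic (1R*,2S*,5S*)-2-bromo-1,4,4-trimethyl-8-oxabicyclo[3.2.1]oct-6-en-3-one | BrC1C(=O)C(C)(C)C2C=CC1(C)O2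
F2 | step 1 | racemic (1R*,2S*,5S*)-2-bromo-1,4,4-trimethyl-8-oxabicyclo[3.2.1]octan-3-one | BrC1C(=O)C(C)(C)C2CCC1(C)O2
F3 | step 1 | racemic (1R*,2R*,4S*)-1,3,3-trimethyl-7-oxabicyclo[2.2.1]heptane-2-carboxylic acid | OC(=O)C1C(C)(C)C2CCC1(C)O2
F4 | step 1 | 1-phenylethylammonium (1R,2R,4S)-1,3,3-trimethyl-7-oxabicyclo[2.2.1]heptane-2-carboxylate (single amine enantiomer, drawn without its configuration) | [O-]C(=O)[C@@H]1C(C)(C)[C@@H]2CC[C@@]1(C)O2.CC([NH3+])c1ccccc1
F5 | step 3 | (1R,2R,5S)-2-bromo-1,4,4-trimethyl-8-oxabicyclo[3.2.1]octan-3-ol (as its alkoxide, C3 configuration not controlled) | Br[C@@H]1C(O)C(C)(C)[C@@H]2CC[C@@]1(C)O2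
F6 | step 3 | (1R,2R,4S)-1,3,3-trimethyl-7-oxabicyclo[2.2.1]heptane-2-carbaldehyde | O=C[C@@H]1C(C)(C)[C@@H]2CC[C@@]1(C)O2
F7 | step 3 | [(1R,2S,4S)-1,3,3-trimethyl-7-oxabicyclo[2.2.1]heptan-2-yl]methanol | OC[C@@H]1C(C)(C)[C@@H]2CC[C@@]1(C)O2
F8 | step 10 | 4-chloro-5-methyl-2H-chromen-2-one | Cc1cccc2oc(=O)cc(Cl)c12
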